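The ten-membered ring is opened at C7–C8, the bond that joins the β-carbon C7 of the butenolide ring (O–C6–C7=C11–C12) to the oxygenated sp3 carbon C8. In the forward sense a nickel-electrocatalysed decarboxylative alkenylation turns the carboxyl group on C8 of an acyclic precursor into an α-silyloxy radical and couples it with the C7 alkenyl bromide. This closes the carbocycle, forms C7–C8 and sets C8 in one operation from either C8 epimer. The precursor is a linear C1–C10 chain that already carries the C4–C5 epoxide, the C1 ketone, the C10 methyl centre and the complete 4-bromo-3-(acetoxymethyl)butenolide, with C8 as an O-silylated N-acyloxyphthalimide.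

Key step: step 16

Remark: germacranolide numbering is used (C1 ketone, C4–C5 epoxide, C6 lactone carbinol, C7=C11, C8 ester carbinol, C10 methyl-bearing carbon, C12 lactone carbonyl, C13 acetoxymethyl). C8 is carried as a mixture of epimers from step 7 to step 15, which is immaterial because C8 is planar in step 16. Compounds 22 and 23 map atom for atom onto the target and needed no stereochemical correction. The carboxylic acid is freed before the bromobutenolide is built, so only one esterification lies between that sensitive unit and the ring closure.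

Step 1
Reactants: 1 nerol
Product: 2 [(2R,3S)-3-methyl-3-(4-methylpent-3-en-1-yl)oxiran-2-yl]methanol
Conditions: Ti(Oi-Pr)4 (cat.), D-(−)-diethyl tartrate (cat.), t-BuOOH, 4 Å MS, CH2Cl2, −20 °C
Reagents that add atoms: tert-butyl hydroperoxide, CC(C)(C)OO
Why: Katsuki–Sharpless asymmetric epoxidation, in which the titanium–D-(−)-tartrate complex binds the allylic hydroxyl and delivers oxygen to the face that gives the (2R,3S) epoxide (C5 R and C4 S of the target), while the remote alkene has no directing hydroxyl and stays untouched.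

Step 2
Reactants: 2 [(2R,3S)-3-methyl-3-(4-methylpent-3-en-1-yl)oxiran-2-yl]methanol
Product: 3 (2R,3S)-2-[(benzyloxy)methyl]-3-methyl-3-(4-methylpent-3-en-1-yl)oxirane
Conditions: NaH, BnBr, Bu4NI (cat.), THF, 0 °C → rt
Reagents that add atoms: benzyl bromide, BrCc1ccccc1
Why: Williamson etherification of the primary alkoxide, which in THF is benzylated faster than it can open the neighbouring epoxide (Payne migration), giving a C6–O protecting group that lasts until its hydrogenolysis in step 10.

Step 3
Reactants: 3 (2R,3S)-2-[(benzyloxy)methyl]-3-methyl-3-(4-methylpent-3-en-1-yl)oxirane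
Product: 4 3-{(2S,3R)-3-[(benzyloxy)methyl]-2-methyloxiran-2-yl}propanal
Conditions: O3, CH2Cl2, −78 °C; then PPh3, −78 °C → rt
Reagents that add atoms: ozone, [O-][O+]=O
Why: Ozonolysis with reductive work-up cleaves the only alkene to the C1 aldehyde and acetone, the epoxide and the benzyl ether being inert to ozone at −78 °C.

Step 4
Reactants: 4 3-{(2S,3R)-3-[(benzyloxy)methyl]-2-methyloxiran-2-yl}propanal
Product: 5 (3R,4S)-1-{(2S,3R)-3-[(benzyloxy)methyl]-2-methyloxiran-2-yl}-4-methylhex-5-en-3-ol
Conditions: trans-2-butene, n-BuLi, KOt-Bu, THF, −78 → −45 °C; (−)-Ipc2BOMe, −78 °C; BF3·OEt2 (0.95 equiv per borinate), −78 °C; then 4, −78 °C; NaOH, H2O2, 0 °C → rt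
Reagents that add atoms: (E)-crotylbis(isopinocampheyl)borane (made in the flask), C/C=C/CB([C@@H]1C[C@@H]2C[C@H]([C@H]1C)C2(C)C)[C@@H]1C[C@@H]2C[C@H]([C@H]1C)C2(C)C
Why: Brown crotylboration through a closed chair transition state, in which the (E)-crotylborane from (−)-Ipc2BOMe adds to the Si face of the aldehyde to give the anti homoallylic alcohol and so sets C10 (S); the C1 carbinol centre is erased later by oxidation, and BF3·OEt2 is kept below one equivalent so that no free Lewis acid meets the epoxide.

Step 5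
Reactants: 5 (3R,4S)-1-{(2S,3R)-3-[(benzyloxy)methyl]-2-methyloxiran-2-yl}-4-methylhex-5-en-3-ol; 6 acryloyl chloride
Product: 7 (3R,4S)-1-{(2S,3R)-3-[(benzyloxy)methyl]-2-methyloxiran-2-yl}-4-methylhex-5-en-3-yl prop-2-enoate
Conditions: i-Pr2NEt, DMAP (cat.), CH2Cl2, 0 °C
Reagents that add atoms: acryloyl chloride, C=CC(=O)Cl
Why: Base-mediated O-acylation of the secondary alcohol with an acid chloride, which attaches the two carbons that become C8 and its carboxyl group.

Step 6
Reactants: 7 (3R,4S)-1-{(2S,3R)-3-[(benzyloxy)methyl]-2-methyloxiran-2-yl}-4-methylhex-5-en-3-yl prop-2-enoate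
Product: 8 (5S,6R)-6-(2-{(2S,3R)-3-[(benzyloxy)methyl]-2-methyloxiran-2-yl}ethyl)-5-methyl-5,6-dihydro-2H-pyran-2-one
Conditions: second-generation Grubbs catalyst (5 mol%), CH2Cl2 (5 mM), 40 °C
Reagents that add atoms: none
Why: Ring-closing metathesis of the acrylate and the vinyl group forms the six-membered α,β-unsaturated lactone with loss of ethene, which ties up C1–O and the future carboxyl group in one ring.

Step 7
Reactants: 8 (5S,6R)-6-(2-{(2S,3R)-3-[(benzyloxy)methyl]-2-methyloxiran-2-yl}ethyl)-5-methyl-5,6-dihydro-2H-pyran-2-one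
Product: 9 (3RS,5S,6R)-6-(2-{(2S,3R)-3-[(benzyloxy)methyl]-2-methyloxiran-2-yl}ethyl)-3-hydroxy-5-methyloxan-2-one
Conditions: Mn(dpm)3 (cat.), PhSiH3, O2 (1 atm), i-PrOH/CH2Cl2, 0 °C → rt
Reagents that add atoms: dioxygen, O=O
Why: Mukaiyama-type hydration of the conjugated lactone, in which hydrogen-atom transfer from a manganese hydride to C9 gives the carbonyl-stabilised C8 radical that is trapped by dioxygen and reduced by the silane to the α-hydroxy lactone; C8 is formed unselectively, which is harmless because it is planarised in step 16.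

Step 8
Reactants: 9 (3RS,5S,6R)-6-(2-{(2S,3R)-3-[(benzyloxy)methyl]-2-methyloxiran-2-yl}ethyl)-3-hydroxy-5-methyloxan-2-one
Product: 10 (3RS,5S,6R)-6-(2-{(2S,3R)-3-[(benzyloxy)methyl]-2-methyloxiran-2-yl}ethyl)-3-[(tert-butyldimethylsilyl)oxy]-5-methyloxan-2-one
Conditions: TBSCl, imidazole, DMF, rt
Reagents that add atoms: tert-butyldimethylsilyl chloride, CC(C)(C)[Si](C)(C)Cl
Why: Imidazole-promoted silylation of the α-hydroxy lactone under conditions free of Lewis acid, which leave the trisubstituted epoxide alone.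

Step 9
Reactants: 10 (3RS,5S,6R)-6-(2-{(2S,3R)-3-[(benzyloxy)methyl]-2-methyloxiran-2-yl}ethyl)-3-[(tert-butyldimethylsilyl)oxy]-5-methyloxan-2-one
Product: 12 (2RS,4S)-7-{(2S,3R)-3-[(benzyloxy)methyl]-2-methyloxiran-2-yl}-2-[(tert-butyldimethylsilyl)oxy]-4-methyl-5-oxoheptanoic acid, via lithium hydroxy carboxylate 11 (not isolated)
Conditions: LiOH, THF/H2O, 0 °C → rt; then TEMPO (cat.), KBr (cat.), NaOCl, NaHCO3, CH2Cl2/H2O, 0 °C; aq. NaHSO4 to pH 4
Reagents that add atoms: lithium hydroxide, [Li+].[OH-]
Why: Saponification opens the δ-lactone and the δ-hydroxy carboxylate is oxidised as its salt by the oxoammonium/hypochlorite couple (Anelli oxidation) before acidification, so it cannot relactonise, which gives the C1 ketone and the free acid without touching C10.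

Step 10
Reactants: 12 (2RS,4S)-7-{(2S,3R)-3-[(benzyloxy)methyl]-2-methyloxiran-2-yl}-2-[(tert-butyldimethylsilyl)oxy]-4-methyl-5-oxoheptanoic acid
Product: 13 (2RS,4S)-2-[(tert-butyldimethylsilyl)oxy]-7-[(2S,3R)-3-(hydroxymethyl)-2-methyloxiran-2-yl]-4-methyl-5-oxoheptanoic acid
Conditions: H2 (1 atm), Pd/C (10 wt%), EtOAc, rt
Reagents that add atoms: none
Why: Hydrogenolysis of the benzyl ether over palladium frees the C6 hydroxyl, while the ketone, the silyl ether, the acid and the non-benzylic epoxide are inert.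

Step 11
Reactants: 13 (2RS,4S)-2-[(tert-butyldimethylsilyl)oxy]-7-[(2S,3R)-3-(hydroxymethyl)-2-methyloxiran-2-yl]-4-methyl-5-oxoheptanoic acid
Product: 14 (2RS,4S)-2-[(tert-butyldimethylsilyl)oxy]-7-[(2S,3S)-3-formyl-2-methyloxiran-2-yl]-4-methyl-5-oxoheptanoic acid
Conditions: TEMPO (cat.), PhI(OAc)2, CH2Cl2, rt
Reagents that add atoms: none
Why: Oxoammonium oxidation of the primary alcohol under anhydrous conditions stops at the aldehyde, tolerates the free acid and cannot epimerise C5, which is an epoxide carbon (the descriptor changes from R to S only because the formyl group outranks C4).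

Step 12
Reactants: 15 ethyl bromopyruvate
Product: 16 ethyl 3-acetoxy-2-oxopropanoate
Conditions: KOAc, acetone, rt
Reagents that add atoms: potassium acetate, CC(=O)[O-].[K+]
Why: SN2 displacement of the activated α-keto bromide by acetate.

Step 13
Reactants: 16 ethyl 3-acetoxy-2-oxopropanoate
Product: 17 ethyl 2-(acetoxymethyl)-3,3-dibromoprop-2-enoate
Conditions: CBr4, PPh3, CH2Cl2, 0 °C
Reagents that add atoms: carbon tetrabromide, BrC(Br)(Br)Br
Why: Ramirez dibromo-olefination of the highly electrophilic α-keto ester carbonyl, which brings in C7 with both bromine atoms.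

Step 14
Reactants: 14 (2RS,4S)-2-[(tert-butyldimethylsilyl)oxy]-7-[(2S,3S)-3-formyl-2-methyloxiran-2-yl]-4-methyl-5-oxoheptanoic acid; 17 ethyl 2-(acetoxymethyl)-3,3-dibromoprop-2-enoate
Product: 20 (2RS,4S)-7-{(2S,3R)-3-[(2S)-4-(acetoxymethyl)-3-bromo-5-oxo-2,5-dihydrofuran-2-yl]-2-methyloxiran-2-yl}-2-[(tert-butyldimethylsilyl)oxy]-4-methyl-5-oxoheptanoic acid, via magnesium carbenoid 18 (not isolated), via magnesium alkoxide adduct 19 (not isolated)
Conditions: 17 (2.2 equiv), i-PrMgCl (2.1 equiv), THF, −78 °C; then 14, −78 → −40 °C; pH 4 phosphate buffer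
Reagents that add atoms: ethyl 2-(acetoxymethyl)-3,3-dibromoprop-2-enoate (17), CCOC(=O)C(COC(C)=O)=C(Br)Br
Why: Bromine–magnesium exchange of the bromide cis to the chelating ester gives a magnesium carbenoid that adds to the aldehyde much faster than to the hindered ketone (its first equivalent is spent on the carboxylic acid), Felkin–Anh attack anti to the epoxide C–O bond should favour the erythro C6 alkoxide with the spatial arrangement of the target, and this alkoxide closes onto the cis ester to give the 4-bromobutenolide with the second bromine left on C7 (carbenoid addition–lactonisation).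

Step 15
Reactants: 20 the bromobutenolide acid; 21 N-hydroxyphthalimide
Product: 22 1,3-dioxoisoindolin-2-yl (2RS,4S)-7-{(2S,3R)-3-[(2S)-4-(acetoxymethyl)-3-bromo-5-oxo-2,5-dihydrofuran-2-yl]-2-methyloxiran-2-yl}-2-[(tert-butyldimethylsilyl)oxy]-4-methyl-5-oxoheptanoate
Conditions: N,N'-diisopropylcarbodiimide, CH2Cl2, 0 °C → rt
Reagents that add atoms: N-hydroxyphthalimide, ON1C(=O)c2ccccc2C1=O
Why: Carbodiimide-mediated esterification of the acid with N-hydroxyphthalimide, run without a nucleophilic amine catalyst so that the vinylogous acyl bromide is not attacked.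

Step 16
Reactants: 22 the C8 N-acyloxyphthalimide (C8-epimeric mixture)
Product: 23 (4S,5R,6R,8R,10S)-13-acetoxy-8-[(tert-butyldimethylsilyl)oxy]-4,5-epoxy-1-oxogermacr-7(11)-en-12,6-olide
Conditions: NiBr2(dme) (20 mol%), 2,2'-bipyridine (24 mol%), AgNO3 (30 mol%), Bu4NPF6, DMF, magnesium anode, reticulated vitreous carbon cathode, undivided cell, constant current, rt, 22 added by syringe pump (final 2 mM)
Reagents that add atoms: none
Why: Proposed new method: Cathodic reduction of the bipyridine complex of NiBr2 gives zerovalent nickel, which inserts into the electron-poor C7–Br bond of the β-bromobutenolide, while single-electron reduction of the N-acyloxyphthalimide (by low-valent nickel or at the cathode) expels phthalimide anion and CO2 and leaves the nucleophilic α-silyloxy radical at C8; capture of this radical by the alkenylnickel gives a trivalent nickel species that reductively eliminates to form C7–C8. The closest known reaction type is the intermolecular nickel-catalysed (zinc-mediated or electroreductive) decarboxylative alkenylation of redox-active esters with alkenyl halides, which works with α-oxy acids and tolerates ketones, esters and epoxides; its use as a ring closure is what is new. The ten-membered carbocycle is closed as a macrocyclising C(sp2)–C(sp3) cross-coupling, by intramolecular radical capture at nickel and reductive elimination from an eleven-membered nickelacycle, so endo/exo rules for radical addition do not apply. The new C8 stereocentre is fixed only at the capture and reductive-elimination stage: the C6 centre, the C4–C5 epoxide and the C10 methyl group limit the conformations of the closing ring and should place the bulky silyloxy group on the outer face (8R), and both C8 epimers of 22 converge because C8 is planar in the radical; a chiral bis(oxazoline) ligand could reinforce the preference. The step needs site selectivity for C7–Br over the allylic acetate, epoxide, ketone and lactone, secured by the much faster oxidative addition into the vinylogous acyl bromide and by the absence of any polar organometallic, and it needs cyclisation to outrun dimerisation and premature reduction, secured by slow addition at high dilution.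

Step 17
Reactants: 23 the C8 silyl ether of the closed germacranolide
Product: 24 (4S,5R,6R,8R,10S)-13-acetoxy-4,5-epoxy-8-hydroxy-1-oxogermacr-7(11)-en-12,6-olide
Conditions: HF·pyridine, pyridine, THF, 0 °C → rt
Reagents that add atoms: none
Why: Fluoride-mediated desilylation with pyridine-buffered hydrogen fluoride cleaves the secondary silyl ether without the basic conditions that could deprotonate C6 next to the epoxide or the strongly acidic ones that could open the epoxide.

Step 18
Reactants: 24 the C8 alcohol; 25 3-methylbut-2-enoyl chloride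
Product: 26 (4S,5R,6R,8R,10S)-13-acetoxy-4,5-epoxy-8-(3-methylbut-2-enoyloxy)-1-oxogermacr-7(11)-en-12,6-olide (CNP0220542.1)
Conditions: pyridine, DMAP (cat.), CH2Cl2, 0 °C
Reagents that add atoms: 3-methylbut-2-enoyl chloride, CC(C)=CC(=O)Cl
Why: O-Acylation of the C8 alcohol with the acid chloride and the weak base pyridine, which avoids the vinylketene pathway that gives the deconjugated ester with stronger amines.

Compound list
1 | nerol, (2Z)-3,7-dimethylocta-2,6-dien-1-ol | CC(C)=CCC/C(C)=C\CO | starting material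
2 | [(2R,3S)-3-methyl-3-(4-methylpent-3-en-1-yl)oxiran-2-yl]methanol | OC[C@H]1O[C@@]1(C)CCC=C(C)C | intermediate
3 | (2R,3S)-2-[(benzyloxy)methyl]-3-methyl-3-(4-methylpent-3-en-1-yl)oxirane | C(OC[C@H]1O[C@@]1(C)CCC=C(C)C)c1ccccc1 | intermediate
4 | 3-{(2S,3R)-3-[(benzyloxy)methyl]-2-methyloxiran-2-yl}propanal | C(OC[C@H]1O[C@@]1(C)CCC=O)c1ccccc1 | intermediate
5 | (3R,4S)-1-{(2S,3R)-3-[(benzyloxy)methyl]-2-methyloxiran-2-yl}-4-methylhex-5-en-3-ol | C(OC[C@H]1O[C@@]1(C)CC[C@@H](O)[C@@H](C)C=C)c1ccccc1 | intermediate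
6 | acryloyl chloride | C=CC(=O)Cl | starting material
7 | (3R,4S)-1-{(2S,3R)-3-[(benzyloxy)methyl]-2-methyloxiran-2-yl}-4-methylhex-5-en-3-yl prop-2-enoate | C(OC[C@H]1O[C@@]1(C)CC[C@@H](OC(=O)C=C)[C@@H](C)C=C)c1ccccc1 | intermediate
8 | (5S,6R)-6-(2-{(2S,3R)-3-[(benzyloxy)methyl]-2-methyloxiran-2-yl}ethyl)-5-methyl-5,6-dihydro-2H-pyran-2-one | C(OC[C@H]1O[C@@]1(C)CC[C@H]1OC(=O)C=C[C@@H]1C)c1ccccc1 | intermediate
9 | (3RS,5S,6R)-6-(2-{(2S,3R)-3-[(benzyloxy)methyl]-2-methyloxiran-2-yl}ethyl)-3-hydroxy-5-methyloxan-2-one | C(OC[C@H]1O[C@@]1(C)CC[C@H]1OC(=O)C(O)C[C@@H]1C)c1ccccc1 | intermediate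
10 | (3RS,5S,6R)-6-(2-{(2S,3R)-3-[(benzyloxy)methyl]-2-methyloxiran-2-yl}ethyl)-3-[(tert-butyldimethylsilyl)oxy]-5-methyloxan-2-one | C(OC[C@H]1O[C@@]1(C)CC[C@H]1OC(=O)C(O[Si](C)(C)C(C)(C)C)C[C@@H]1C)c1ccccc1 | intermediate
11 | lithium (2RS,4S,5R)-7-{(2S,3R)-3-[(benzyloxy)methyl]-2-methyloxiran-2-yl}-2-[(tert-butyldimethylsilyl)oxy]-5-hydroxy-4-methylheptanoate | C(OC[C@H]1O[C@@]1(C)CC[C@@H](O)[C@@H](C)CC(O[Si](C)(C)C(C)(C)C)C(=O)[O-])c1ccccc1.[Li+] | intermediate (not isolated)
12 | (2RS,4S)-7-{(2S,3R)-3-[(benzyloxy)methyl]-2-methyloxiran-2-yl}-2-[(tert-butyldimethylsilyl)oxy]-4-methyl-5-oxoheptanoic acid | C(OC[C@H]1O[C@@]1(C)CCC(=O)[C@@H](C)CC(O[Si](C)(C)C(C)(C)C)C(=O)O)c1ccccc1 | intermediate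
13 | (2RS,4S)-2-[(tert-butyldimethylsilyl)oxy]-7-[(2S,3R)-3-(hydroxymethyl)-2-methyloxiran-2-yl]-4-methyl-5-oxoheptanoic acid | OC[C@H]1O[C@@]1(C)CCC(=O)[C@@H](C)CC(O[Si](C)(C)C(C)(C)C)C(=O)O | intermediate
14 | (2RS,4S)-2-[(tert-butyldimethylsilyl)oxy]-7-[(2S,3S)-3-formyl-2-methyloxiran-2-yl]-4-methyl-5-oxoheptanoic acid | O=C[C@H]1O[C@@]1(C)CCC(=O)[C@@H](C)CC(O[Si](C)(C)C(C)(C)C)C(=O)O | intermediate
15 | ethyl bromopyruvate (ethyl 3-bromo-2-oxopropanoate) | CCOC(=O)C(=O)CBr | starting material
16 | ethyl 3-acetoxy-2-oxopropanoate | CCOC(=O)C(=O)COC(C)=O | intermediate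
17 | ethyl 2-(acetoxymethyl)-3,3-dibromoprop-2-enoate | CCOC(=O)C(COC(C)=O)=C(Br)Br | intermediate
18 | ethyl (2E)-2-(acetoxymethyl)-3-bromo-3-(chloromagnesio)prop-2-enoate (magnesium cis to the ester) | CCOC(=O)/C(COC(C)=O)=C(/Br)[Mg]Cl | intermediate (not isolated)
19 | bis(chloromagnesium) salt (C6 alkoxide, carboxylate) of the open-chain ethyl ester adduct of 18 and 14 | CCOC(=O)/C(COC(C)=O)=C(/Br)[C@@H](O[Mg]Cl)[C@H]1O[C@@]1(C)CCC(=O)[C@@H](C)CC(O[Si](C)(C)C(C)(C)C)C(=O)O[Mg]Cl | intermediate (not isolated)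
20 | (2RS,4S)-7-{(2S,3R)-3-[(2S)-4-(acetoxymethyl)-3-bromo-5-oxo-2,5-dihydrofuran-2-yl]-2-methyloxiran-2-yl}-2-[(tert-butyldimethylsilyl)oxy]-4-methyl-5-oxoheptanoic acid | CC(=O)OCC1=C(Br)[C@@H](OC1=O)[C@H]2O[C@@]2(C)CCC(=O)[C@@H](C)CC(O[Si](C)(C)C(C)(C)C)C(=O)O | intermediate
21 | N-hydroxyphthalimide | ON1C(=O)c2ccccc2C1=O | starting material
22 | 1,3-dioxoisoindolin-2-yl ester of 20 (key-step precursor, C8 epimers) | CC(=O)OCC1=C(Br)[C@@H](OC1=O)[C@H]2O[C@@]2(C)CCC(=O)[C@@H](C)CC(O[Si](C)(C)C(C)(C)C)C(=O)ON3C(=O)c4ccccc4C3=O | intermediate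
23 | (4S,5R,6R,8R,10S)-13-acetoxy-8-[(tert-butyldimethylsilyl)oxy]-4,5-epoxy-1-oxogermacr-7(11)-en-12,6-olide (key-step product) | CC(=O)OCC1=C2[C@@H](OC1=O)[C@H]1O[C@@]1(C)CCC(=O)[C@@H](C)C[C@H]2O[Si](C)(C)C(C)(C)C | intermediate
24 | (4S,5R,6R,8R,10S)-13-acetoxy-4,5-epoxy-8-hydroxy-1-oxogermacr-7(11)-en-12,6-olide | CC(=O)OCC1=C2[C@@H](OC1=O)[C@H]1O[C@@]1(C)CCC(=O)[C@@H](C)C[C@H]2O | intermediate
25 | 3-methylbut-2-enoyl chloride (senecioyl chloride) | CC(C)=CC(=O)Cl | starting material
26 | (4S,5R,6R,8R,10S)-13-acetoxy-4,5-epoxy-8-(3-methylbut-2-enoyloxy)-1-oxogermacr-7(11)-en-12,6-olide, CNP0220542.1 | CC(=O)OCC1=C2[C@@H](OC1=O)[C@H]1O[C@@]1(C)CCC(=O)[C@@H](C)C[C@H]2OC(=O)C=C(C)C | target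

Total step count: 18 (steps 12 and 13 are a two-step side branch to reagent 17).
Longest linear sequence: 16 steps (steps 1–11 and 14–18, from nerol).

Steps most likely to fail

Step 16. The ring closure may lose to intermolecular coupling, or to premature reduction of the C7–Br bond or of the C8 radical, and capture at C8 may occur on the wrong face. The fallback forms the same C7–C8 bond by known chemistry; it sets out from 20 and returns at 24. The silyl ether of 20 would be cleaved with HF·pyridine to the α-hydroxy acid F1. Oxidative decarboxylation of F1 with Pb(OAc)4 in CH2Cl2 at 0 °C would give the C8 aldehyde, (3S)-6-{(2S,3R)-3-[(2S)-4-(acetoxymethyl)-3-bromo-5-oxo-2,5-dihydrofuran-2-yl]-2-methyloxiran-2-yl}-3-methyl-4-oxohexanal F2. An intramolecular Nozaki–Hiyama–Kishi reaction (CrCl2, NiCl2 cat., DMSO/THF, high dilution, rt) would then add the C7 alkenyl bromide to the aldehyde, selectively over the ketone, and give 24 as C8 epimers. The (8R) alcohol would go on to step 18; the (8S) alcohol could be inverted by Mitsunobu esterification with 3-methylbut-2-enoic acid to give 26.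

Step 14. The organomagnesium may attack the acetate or the ketone, magnesium halide may open the epoxide on warming, or facial selectivity at C6 may be poor. The fallback replaces the basic magnesium reagent by an organochromium one; it sets out from 14 and 17 and returns at 20. Carbenoid 18, made from 17 as in step 14, would be quenched at −78 °C with I2 to give ethyl (2Z)-2-(acetoxymethyl)-3-bromo-3-iodoprop-2-enoate F3, with iodine cis to the ester. A Nozaki–Hiyama–Kishi coupling of 14 with F3 (CrCl2, NiCl2 cat., DMF, rt) should engage only the C–I bond and only the aldehyde, and the chromium alkoxide should lactonise onto the cis ester to give 20. If the C6 ratio stays poor, the epimers would be separated at this stage.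

Step 9. The δ-hydroxy acid may relactonise before it is oxidised, or the aqueous hypochlorite may oxidise incompletely or chlorinate next to the ketone. The fallback traps the acid as an ester and oxidises in an organic medium; it sets out from 10 and returns at 13. After saponification with LiOH, the lithium carboxylate 11 would be alkylated in DMF with benzyl bromide to the benzyl (2RS,4S,5R)-5-hydroxy ester F4. Dess–Martin periodinane in CH2Cl2 would oxidise F4 to the benzyl keto ester F5. Hydrogenolysis (H2, Pd/C, EtOAc) would then remove both benzyl groups at once and give 13, so step 10 is absorbed.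

Further compounds
F1 | step 16 | (2RS,4S)-7-{(2S,3R)-3-[(2S)-4-(acetoxymethyl)-3-bromo-5-oxo-2,5-dihydrofuran-2-yl]-2-methyloxiran-2-yl}-2-hydroxy-4-methyl-5-oxoheptanoic acid | CC(=O)OCC1=C(Br)[C@@H](OC1=O)[C@H]2O[C@@]2(C)CCC(=O)[C@@H](C)CC(O)C(=O)O
F2 | step 16 | (3S)-6-{(2S,3R)-3-[(2S)-4-(acetoxymethyl)-3-bromo-5-oxo-2,5-dihydrofuran-2-yl]-2-methyloxiran-2-yl}-3-methyl-4-oxohexanal | CC(=O)OCC1=C(Br)[C@@H](OC1=O)[C@H]2O[C@@]2(C)CCC(=O)[C@@H](C)CC=O
F3 | step 14 | ethyl (2Z)-2-(acetoxymethyl)-3-bromo-3-iodoprop-2-enoate | CCOC(=O)/C(COC(C)=O)=C(/Br)I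
F4 | step 9 | benzyl (2RS,4S,5R)-7-{(2S,3R)-3-[(benzyloxy)methyl]-2-methyloxiran-2-yl}-2-[(tert-butyldimethylsilyl)oxy]-5-hydroxy-4-methylheptanoate | C(OC[C@H]1O[C@@]1(C)CC[C@@H](O)[C@@H](C)CC(O[Si](C)(C)C(C)(C)C)C(=O)OCc1ccccc1)c1ccccc1
F5 | step 9 | benzyl (2RS,4S)-7-{(2S,3R)-3-[(benzyloxy)methyl]-2-methyloxiran-2-yl}-2-[(tert-butyldimethylsilyl)oxy]-4-methyl-5-oxoheptanoate | C(OC[C@H]1O[C@@]1(C)CCC(=O)[C@@H](C)CC(O[Si](C)(C)C(C)(C)C)C(=O)OCc1ccccc1)c1ccccc1
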